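The key step exploits the fact that C2–C3 of ring A (labdane numbering) is the only unsubstituted CH2–CH2 link, flanked by the quaternary carbons C4 and C10, so it can be made as an olefin and then erased. Ring B is built first: C10 is set by Pd-catalysed asymmetric allylation, giving a monocyclic triene that carries an allyl group (C1–C2) on C10 and a 1,1-dimethylallyl group (C4–C3) on sp2 C5. Ring-closing metathesis then forms C2=C3 and closes ring A in one operation; a single hydrogenation removes that olefin and sets C5 trans. Enol-triflate chemistry at C9 fixes the C8=C9 olefin, and a B-alkyl Suzuki coupling with a glycidate-derived iodo-butenolide completes the target.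

Key step: step 5

Remark (numbering): ring A = C1–C5 and C10, ring B = C5–C10, side chain C11–C15, butenolide C16–C19 (C4 gem-dimethyl, C10 angular methyl).
Remark (assumption): the (R)-antipode of t-Bu-PHOX in step 4 is chosen by analogy with the sense of induction of 2-methylcyclohexanone enol carbonates; the (S)-ligand is used if the dienolate responds in the opposite sense.
Remark (assumption): 11 is carried as a mixture of C8 epimers (no descriptor at that carbon in its SMILES), because C8 becomes sp2 in step 8.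

Step 1
Reactants: 1 2-methylcyclohexane-1,3-dione
Product: 2 3-ethoxy-2-methylcyclohex-2-en-1-one
Conditions: EtOH, TsOH·H2O (cat.), toluene, reflux, Dean–Stark
Reagents that add atoms: ethanol, CCO
Why: Acid-catalysed vinylogous esterification of the enolised 1,3-dione, driven by azeotropic removal of water.

Step 2
Reactants: 2 3-ethoxy-2-methylcyclohex-2-en-1-one
Product: 4 2-methyl-3-(2-methylbut-3-en-2-yl)cyclohex-2-en-1-one, via tertiary carbinol 3 (not isolated)
Conditions: prenylMgCl, THF, −78 to 0 °C; then 1 M HCl, rt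
Reagents that add atoms: prenylmagnesium chloride, CC(C)=CC[Mg]Cl; water, O
Why: Stork–Danheiser sequence in which the allylic Grignard reagent adds 1,2 through its γ-carbon (cyclic SE2′ transition state) and aqueous acid hydrolyses the enol ether and dehydrates to the transposed enone, joining C4 (gem-dimethyl, vinyl) to C5 without creating a stereocentre.

Step 3
Reactants: 4 2-methyl-3-(2-methylbut-3-en-2-yl)cyclohex-2-en-1-one
Product: 6 allyl 2-methyl-3-(2-methylbut-3-en-2-yl)cyclohexa-1,3-dien-1-yl carbonate, via sodium dienolate 5 (not isolated)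
Conditions: NaH, t-BuOH (cat.), THF, 0 °C to rt; then ClCO2CH2CH=CH2, −78 °C
Reagents that add atoms: allyl chloroformate, C=CCOC(=O)Cl
Why: Equilibrating deprotonation should give the extended (γ-deprotonated) dienolate rather than the kinetic α′-enolate, and the hard chloroformate acylates it on oxygen (enol carbonate formation); any C-acylated β-keto ester would feed the same Pd enolate in step 4.

Step 4
Reactants: 6 allyl 2-methyl-3-(2-methylbut-3-en-2-yl)cyclohexa-1,3-dien-1-yl carbonate
Product: 7 (S)-2-methyl-3-(2-methylbut-3-en-2-yl)-2-(prop-2-en-1-yl)cyclohex-3-en-1-one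
Conditions: Pd2(dba)3 (2.5 mol%), (R)-t-Bu-PHOX (6 mol%), THF, 25 °C
Reagents that add atoms: none
Why: Pd-catalysed decarboxylative asymmetric allylic alkylation (Tsuji–Trost type), in which ionisation and loss of CO2 give a PHOX-ligated allyl-Pd dienolate that forms the C10–C1 bond at the α-carbon, the ligand selecting the enolate face so that the (S)-quaternary centre C10 is expected.

Step 5
Reactants: 7 (S)-2-methyl-3-(2-methylbut-3-en-2-yl)-2-(prop-2-en-1-yl)cyclohex-3-en-1-one
Product: 8 (S)-5,5,8a-trimethyl-3,5,8,8a-tetrahydronaphthalen-1(2H)-one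
Conditions: Grubbs II (3 mol%), CH2Cl2 (5 mM), 40 °C
Reagents that add atoms: none
Why: Ring-closing olefin metathesis: the Ru alkylidene loads on the unhindered allyl terminus (C2), and [2+2] cycloaddition with the neopentyl-type vinyl group on C4 followed by cycloreversion expels ethene and leaves the C2=C3 double bond. The closest known reaction type is RCM of 1,7-dienes to cyclohexenes that carry an allylic quaternary carbon. Ring A is closed as a six-membered ring with the new olefin endocyclic (C10–C1–C2=C3–C4–C5). No stereocentre is created; C10 passes through untouched and the ring fixes the C2=C3 geometry as cis. The step needs chemoselectivity for the two monosubstituted olefins over the ring-B C5=C6 bond, and cyclisation over oligomerisation; the trisubstituted C5=C6 bond between two quaternary carbons should be inert to the catalyst, and the quaternary C4 and C10 together with sp2 C5 hold both arms on the same edge of ring B (gem-dialkyl effect), so closure at high dilution should outrun cross-metathesis.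

Step 6
Reactants: 8 (S)-5,5,8a-trimethyl-3,5,8,8a-tetrahydronaphthalen-1(2H)-one
Product: 9 (4aS,8aS)-5,5,8a-trimethyloctahydronaphthalen-1(2H)-one
Conditions: H2 (4 bar), 10% Pd/C, EtOAc, rt
Reagents that add atoms: none
Why: Heterogeneous catalytic hydrogenation saturates C2=C3 and then the ring-fusion C5=C6 olefin, with hydrogen expected on the α-face opposite the axial C10 methyl and the 4β-methyl, so that C5 is set as 5α-H (trans-decalin) while the ketone is untouched.

Step 7
Reactants: 9 (4aS,8aS)-5,5,8a-trimethyloctahydronaphthalen-1(2H)-one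
Product: 11 (4aS,8aS)-2,5,5,8a-tetramethyloctahydronaphthalen-1(2H)-one (C2 epimers), via lithium enolate 10 (not isolated)
Conditions: LDA, THF, −78 °C; MeI, −78 to 0 °C
Reagents that add atoms: iodomethane, CI
Why: Enolate alkylation in which C8 is the only enolisable position (C10 is quaternary), so monomethylation should be regiospecific, and the new C8 configuration is irrelevant because it is erased in step 8.

Step 8
Reactants: 11 (4aS,8aS)-2,5,5,8a-tetramethyloctahydronaphthalen-1(2H)-one
Product: 13 (4aS,8aS)-2,5,5,8a-tetramethyl-3,4,4a,5,6,7,8,8a-octahydronaphthalen-1-yl trifluoromethanesulfonate, via potassium enolate 12 (not isolated)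
Conditions: KHMDS, THF, −78 to 0 °C; PhNTf2, −78 °C to rt
Reagents that add atoms: N-phenylbis(trifluoromethanesulfonimide), O=S(=O)(N(c1ccccc1)S(=O)(=O)C(F)(F)F)C(F)(F)F
Why: Enol triflate formation, in which deprotonation can occur only at C8 and O-triflylation of the tetrasubstituted enolate fixes the C8=C9 double bond regiospecifically.

Step 9
Reactants: 13 (4aS,8aS)-2,5,5,8a-tetramethyl-3,4,4a,5,6,7,8,8a-octahydronaphthalen-1-yl trifluoromethanesulfonate
Product: 14 (4aS,8aS)-1-ethenyl-2,5,5,8a-tetramethyl-3,4,4a,5,6,7,8,8a-octahydronaphthalene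
Conditions: CH2=CHSnBu3, Pd(PPh3)4 (5 mol%), LiCl, THF, 65 °C
Reagents that add atoms: tributyl(vinyl)stannane, C=C[Sn](CCCC)(CCCC)CCCC
Why: Stille coupling of the hindered alkenyl triflate with a small vinylstannane (LiCl-assisted) installs C11–C12 while the C8=C9 olefin stays in place.

Step 10
Reactants: 15 tert-butyldimethyl(prop-2-yn-1-yloxy)silane; 16 methyl (R)-oxirane-2-carboxylate
Product: 18 methyl (R)-6-[(tert-butyldimethylsilyl)oxy]-2-hydroxyhex-4-ynoate, via lithium acetylide 17 (not isolated)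
Conditions: n-BuLi, THF, −78 °C; BF3·OEt2; then 16, −78 °C
Reagents that add atoms: none
Why: BF3-mediated alkynylation of an epoxide (Yamaguchi–Hirao type), in which the alkynyl nucleophile opens the glycidate by SN2 at the unsubstituted carbon (future C15) and leaves the C–O stereocentre (future C16, R) untouched.

Step 11
Reactants: 18 methyl (R)-6-[(tert-butyldimethylsilyl)oxy]-2-hydroxyhex-4-ynoate
Product: 19 (R)-6-[(tert-butyldimethylsilyl)oxy]-2-hydroxy-N-methoxy-N-methylhex-4-ynamide
Conditions: MeNH(OMe)·HCl, i-PrMgCl, THF, −20 to 0 °C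
Reagents that add atoms: N,O-dimethylhydroxylamine hydrochloride, CNOC.Cl
Why: Weinreb amide formation by aminolysis of the ester with the chloromagnesium amide, the free hydroxyl being carried as its magnesium alkoxide so that the stereocentre is not enolised.

Step 12
Reactants: 19 (R)-6-[(tert-butyldimethylsilyl)oxy]-2-hydroxy-N-methoxy-N-methylhex-4-ynamide
Product: 20 (R)-7-[(tert-butyldimethylsilyl)oxy]-3-hydroxy-1-(methoxymethoxy)hept-5-yn-2-one
Conditions: Bu3SnCH2OMOM, n-BuLi, THF, −78 °C; then 19, −78 °C; aq. NH4Cl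
Reagents that add atoms: tributyl[(methoxymethoxy)methyl]stannane, CCCC[Sn](CCCC)(CCCC)COCOC
Why: Weinreb ketone synthesis in which (methoxymethoxy)methyllithium from tin–lithium exchange (the first equivalent is consumed by the hydroxyl) adds once to the amide through a stable chelated tetrahedral intermediate, giving the α-hydroxy ketone without over-addition.

Step 13
Reactants: 20 (R)-7-[(tert-butyldimethylsilyl)oxy]-3-hydroxy-1-(methoxymethoxy)hept-5-yn-2-one
Product: 21 (R)-5-{4-[(tert-butyldimethylsilyl)oxy]but-2-yn-1-yl}-4-[(methoxymethoxy)methyl]furan-2(5H)-one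
Conditions: Ph3P=C=C=O, toluene, 90 °C
Reagents that add atoms: (triphenylphosphoranylidene)ketene, O=C=C=P(c1ccccc1)(c1ccccc1)c1ccccc1
Why: Bestmann ylide domino reaction, in which the secondary hydroxyl adds to the ketenylidene phosphorane and the resulting ester ylide closes by intramolecular Wittig olefination on the adjacent ketone, forming the butenolide under neutral conditions so that C16 is retained.

Step 14
Reactants: 21 (R)-5-{4-[(tert-butyldimethylsilyl)oxy]but-2-yn-1-yl}-4-[(methoxymethoxy)methyl]furan-2(5H)-one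
Product: 22 (R)-5-(4-hydroxybut-2-yn-1-yl)-4-(hydroxymethyl)furan-2(5H)-one
Conditions: AcCl (cat.), MeOH, 40 °C
Reagents that add atoms: none
Why: Acid-catalysed methanolysis removes the silyl ether and the MOM acetal in one operation, conditions to which the butenolide and the alkyne should be stable.

Step 15
Reactants: 22 (R)-5-(4-hydroxybut-2-yn-1-yl)-4-(hydroxymethyl)furan-2(5H)-one
Product: 24 (R)-5-[(Z)-4-hydroxy-3-iodobut-2-en-1-yl]-4-(hydroxymethyl)furan-2(5H)-one, via alkenylstannane 23 (not isolated)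
Conditions: Bu3SnH, [Cp*RuCl]4 (2 mol%), CH2Cl2, rt; then I2, 0 °C
Reagents that add atoms: iodine, II
Why: Hydroxyl-directed Ru-catalysed trans-hydrostannation places tin on the alkyne carbon next to the propargylic OH by anti addition, and iododestannylation with retention should give the 2-iodo allylic alcohol with iodine cis to C15.

Step 16
Reactants: 14 (4aS,8aS)-1-ethenyl-2,5,5,8a-tetramethyl-3,4,4a,5,6,7,8,8a-octahydronaphthalene; 24 (R)-5-[(Z)-4-hydroxy-3-iodobut-2-en-1-yl]-4-(hydroxymethyl)furan-2(5H)-one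
Product: 26 (R)-4-(hydroxymethyl)-5-{(E)-3-(hydroxymethyl)-5-[(4aS,8aS)-2,5,5,8a-tetramethyl-3,4,4a,5,6,7,8,8a-octahydronaphthalen-1-yl]pent-2-en-1-yl}furan-2(5H)-one, via B-alkyl-9-BBN 25 (not isolated)
Conditions: 9-BBN, THF, rt; then 24, Pd(dppf)Cl2 (5 mol%), AsPh3, K3PO4 (aq), DMF, rt
Reagents that add atoms: none
Why: Anti-Markovnikov hydroboration of the terminal vinyl group (the tetrasubstituted olefin is inert) followed by B-alkyl Suzuki–Miyaura coupling forms C12–C13 with retention of the alkenyl iodide geometry, which corresponds to the (E)-olefin of the target, and free hydroxyls are tolerated.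

Compound list
1 | 2-methylcyclohexane-1,3-dione | CC1C(=O)CCCC1=O | starting material
2 | 3-ethoxy-2-methylcyclohex-2-en-1-one | CCOC1=C(C)C(=O)CCC1 | intermediate
3 | 3-ethoxy-2-methyl-1-(2-methylbut-3-en-2-yl)cyclohex-2-en-1-ol (racemic, not isolated) | CCOC1=C(C)C(O)(C(C)(C)C=C)CCC1 | intermediate
4 | 2-methyl-3-(2-methylbut-3-en-2-yl)cyclohex-2-en-1-one | CC1=C(C(C)(C)C=C)CCCC1=O | intermediate
5 | sodium 2-methyl-3-(2-methylbut-3-en-2-yl)cyclohexa-1,3-dien-1-olate (not isolated) | [Na+].[O-]C1=C(C)C(C(C)(C)C=C)=CCC1 | intermediate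
6 | allyl 2-methyl-3-(2-methylbut-3-en-2-yl)cyclohexa-1,3-dien-1-yl carbonate | C=CCOC(=O)OC1=C(C)C(C(C)(C)C=C)=CCC1 | intermediate
7 | (S)-2-methyl-3-(2-methylbut-3-en-2-yl)-2-(prop-2-en-1-yl)cyclohex-3-en-1-one | C=CC[C@]1(C)C(=O)CCC=C1C(C)(C)C=C | intermediate
8 | (S)-5,5,8a-trimethyl-3,5,8,8a-tetrahydronaphthalen-1(2H)-one (C4=C4a and C6=C7 olefins) | O=C1[C@@]2(C)CC=CC(C)(C)C2=CCC1 | intermediate
9 | (4aS,8aS)-5,5,8a-trimethyloctahydronaphthalen-1(2H)-one | O=C1[C@@]2(C)CCCC(C)(C)[C@@H]2CCC1 | intermediate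
10 | lithium enolate of 9 (not isolated) | [Li+].[O-]C=1[C@@]2(C)CCCC(C)(C)[C@@H]2CCC=1 | intermediate
11 | (4aS,8aS)-2,5,5,8a-tetramethyloctahydronaphthalen-1(2H)-one (C2 epimers) | O=C1[C@@]2(C)CCCC(C)(C)[C@@H]2CCC1C | intermediate
12 | potassium enolate of 11 (not isolated) | [K+].[O-]C=1[C@@]2(C)CCCC(C)(C)[C@@H]2CCC=1C | intermediate
13 | (4aS,8aS)-2,5,5,8a-tetramethyl-3,4,4a,5,6,7,8,8a-octahydronaphthalen-1-yl trifluoromethanesulfonate | CC1=C(OS(=O)(=O)C(F)(F)F)[C@@]2(C)CCCC(C)(C)[C@@H]2CC1 | intermediate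
14 | (4aS,8aS)-1-ethenyl-2,5,5,8a-tetramethyl-3,4,4a,5,6,7,8,8a-octahydronaphthalene | CC1=C(C=C)[C@@]2(C)CCCC(C)(C)[C@@H]2CC1 | intermediate
15 | tert-butyldimethyl(prop-2-yn-1-yloxy)silane | C#CCO[Si](C)(C)C(C)(C)C | starting material
16 | methyl (R)-oxirane-2-carboxylate (methyl (R)-glycidate) | COC(=O)[C@H]1CO1 | starting material
17 | lithium acetylide of 15 (not isolated) | [Li]C#CCO[Si](C)(C)C(C)(C)C | intermediate
18 | methyl (R)-6-[(tert-butyldimethylsilyl)oxy]-2-hydroxyhex-4-ynoate | COC(=O)[C@H](O)CC#CCO[Si](C)(C)C(C)(C)C | intermediate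
19 | (R)-6-[(tert-butyldimethylsilyl)oxy]-2-hydroxy-N-methoxy-N-methylhex-4-ynamide | CON(C)C(=O)[C@H](O)CC#CCO[Si](C)(C)C(C)(C)C | intermediate
20 | (R)-7-[(tert-butyldimethylsilyl)oxy]-3-hydroxy-1-(methoxymethoxy)hept-5-yn-2-one | COCOCC(=O)[C@H](O)CC#CCO[Si](C)(C)C(C)(C)C | intermediate
21 | (R)-5-{4-[(tert-butyldimethylsilyl)oxy]but-2-yn-1-yl}-4-[(methoxymethoxy)methyl]furan-2(5H)-one | O=C1C=C(COCOC)[C@@H](CC#CCO[Si](C)(C)C(C)(C)C)O1 | intermediate
22 | (R)-5-(4-hydroxybut-2-yn-1-yl)-4-(hydroxymethyl)furan-2(5H)-one | O=C1C=C(CO)[C@@H](CC#CCO)O1 | intermediate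
23 | (R)-5-[(Z)-4-hydroxy-3-(tributylstannyl)but-2-en-1-yl]-4-(hydroxymethyl)furan-2(5H)-one (not isolated) | O=C1C=C(CO)[C@@H](C/C=C(/CO)[Sn](CCCC)(CCCC)CCCC)O1 | intermediate
24 | (R)-5-[(Z)-4-hydroxy-3-iodobut-2-en-1-yl]-4-(hydroxymethyl)furan-2(5H)-one | O=C1C=C(CO)[C@@H](C/C=C(/CO)I)O1 | intermediate
25 | 9-{2-[(4aS,8aS)-2,5,5,8a-tetramethyl-3,4,4a,5,6,7,8,8a-octahydronaphthalen-1-yl]ethyl}-9-borabicyclo[3.3.1]nonane (not isolated) | CC1=C(CCB3C4CCCC3CCC4)[C@@]2(C)CCCC(C)(C)[C@@H]2CC1 | intermediate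
26 | (R)-4-(hydroxymethyl)-5-{(E)-3-(hydroxymethyl)-5-[(4aS,8aS)-2,5,5,8a-tetramethyl-3,4,4a,5,6,7,8,8a-octahydronaphthalen-1-yl]pent-2-en-1-yl}furan-2(5H)-one (CNP0238475.3) | CC1=C(CC/C(=C\C[C@H]2OC(=O)C=C2CO)CO)[C@@]2(C)CCCC(C)(C)[C@@H]2CC1 | target

Total step count: 16. Longest linear sequence: 10 steps (steps 1–9 and 16); the butenolide branch is 6 steps (steps 10–15) before the coupling.

Steps most likely to fail

Step 4 (with its substrate from step 3). The dienolate may be trapped or allylated at the α′ instead of the α position, and the bulky 1,1-dimethylallyl neighbour may erode the enantioselectivity of the Pd-enolate allylation. The fallback sets out from 1 and returns at 8; it sets C10 by reduction instead of alkylation and keeps the same ring-closing bond formation. C-Allylation of 1 (allyl acetate, Pd(PPh3)4, Et3N) would give 2-methyl-2-(prop-2-en-1-yl)cyclohexane-1,3-dione F1. Noyori asymmetric transfer hydrogenation, with the TsDPEN–Ru antipode that delivers the 2R ketol, would desymmetrise it to (2R,3R)-3-hydroxy-2-methyl-2-(prop-2-en-1-yl)cyclohexan-1-one F2. Excess prenylMgCl would add to the remaining ketone to give (1R,2R)-2-methyl-3-(2-methylbut-3-en-2-yl)-2-(prop-2-en-1-yl)cyclohexane-1,3-diol F3. Ring-closing metathesis (Grubbs II) would close ring A to (1R,8aR)-5,5,8a-trimethyl-1,2,3,4,4a,5,8,8a-octahydronaphthalene-1,4a-diol F4. Dess–Martin oxidation of the secondary alcohol would give (8aS)-4a-hydroxy-5,5,8a-trimethyl-3,4,4a,5,8,8a-hexahydronaphthalen-1(2H)-one F5. Burgess dehydration of the tertiary alcohol, for which only C6 carries β-hydrogens, would return dienone 8.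

Step 6. Reduction of the hindered trisubstituted C5=C6 bond may stall, or hydrogen may be delivered from the β-face and give the cis-fused ketone. The fallback sets out from 8 and returns at 9. Only C2=C3 is hydrogenated with Wilkinson's catalyst to give (S)-5,5,8a-trimethyl-3,5,6,7,8,8a-hexahydronaphthalen-1(2H)-one F6. C5=C6 is then reduced by Mn-catalysed hydrogen-atom-transfer hydrogenation (Mn(dpm)3, PhSiH3, TBHP, i-PrOH), where the tertiary C5 radical should take up hydrogen to give the thermodynamically preferred trans-decalin 9.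

Step 16. The aqueous base may epimerise C16 or open the butenolide, and the alkylborane may protodeboronate before transmetalation. The fallback sets out from 14 and returns at 26 by a base-free Negishi coupling. Hydroboration of 14 to 25 and iodination (I2, NaOMe) would give (4aS,8aS)-1-(2-iodoethyl)-2,5,5,8a-tetramethyl-3,4,4a,5,6,7,8,8a-octahydronaphthalene F7. Iodide 24 is protected (TBSCl, imidazole) as (R)-5-{(Z)-4-[(tert-butyldimethylsilyl)oxy]-3-iodobut-2-en-1-yl}-4-{[(tert-butyldimethylsilyl)oxy]methyl}furan-2(5H)-one F9. Zinc insertion into F7 (Zn, LiCl, THF) would give {2-[(4aS,8aS)-2,5,5,8a-tetramethyl-3,4,4a,5,6,7,8,8a-octahydronaphthalen-1-yl]ethyl}zinc iodide F8, which is coupled with F9 (Pd(dppf)Cl2, THF, rt) to give the bis-TBS ether of the target F10. HF·pyridine then releases 26.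

Further compounds
F1 | step 4 | 2-methyl-2-(prop-2-en-1-yl)cyclohexane-1,3-dione | C=CCC1(C)C(=O)CCCC1=O
F2 | step 4 | (2R,3R)-3-hydroxy-2-methyl-2-(prop-2-en-1-yl)cyclohexan-1-one | O[C@H]1[C@@](C)(CC=C)C(=O)CCC1
F3 | step 4 | (1R,2R)-2-methyl-3-(2-methylbut-3-en-2-yl)-2-(prop-2-en-1-yl)cyclohexane-1,3-diol (C3 epimers) | O[C@H]1[C@@](C)(CC=C)C(O)(C(C)(C)C=C)CCC1
F4 | step 4 | (1R,8aR)-5,5,8a-trimethyl-1,2,3,4,4a,5,8,8a-octahydronaphthalene-1,4a-diol (C4a epimers) | O[C@H]1[C@@]2(C)CC=CC(C)(C)C2(O)CCC1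
F5 | step 4 | (8aS)-4a-hydroxy-5,5,8a-trimethyl-3,4,4a,5,8,8a-hexahydronaphthalen-1(2H)-one (C4a epimers) | O=C1[C@@]2(C)CC=CC(C)(C)C2(O)CCC1
F6 | step 6 | (S)-5,5,8a-trimethyl-3,5,6,7,8,8a-hexahydronaphthalen-1(2H)-one | O=C1[C@@]2(C)CCCC(C)(C)C2=CCC1
F7 | step 16 | (4aS,8aS)-1-(2-iodoethyl)-2,5,5,8a-tetramethyl-3,4,4a,5,6,7,8,8a-octahydronaphthalene | CC1=C(CCI)[C@@]2(C)CCCC(C)(C)[C@@H]2CC1
F8 | step 16 | {2-[(4aS,8aS)-2,5,5,8a-tetramethyl-3,4,4a,5,6,7,8,8a-octahydronaphthalen-1-yl]ethyl}zinc iodide | CC1=C(CC[Zn]I)[C@@]2(C)CCCC(C)(C)[C@@H]2CC1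
F9 | step 16 | (R)-5-{(Z)-4-[(tert-butyldimethylsilyl)oxy]-3-iodobut-2-en-1-yl}-4-{[(tert-butyldimethylsilyl)oxy]methyl}furan-2(5H)-one | O=C1C=C(CO[Si](C)(C)C(C)(C)C)[C@@H](C/C=C(/CO[Si](C)(C)C(C)(C)C)I)O1
F10 | step 16 | bis-TBS ether of 26 | CC1=C(CC/C(=C\C[C@H]2OC(=O)C=C2CO[Si](C)(C)C(C)(C)C)CO[Si](C)(C)C(C)(C)C)[C@@]2(C)CCCC(C)(C)[C@@H]2CC1
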